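The synthesis rests on cutting the salicylate ring at C3–C4 and C1–C6. The cut exploits the ring's 1,2,3-pattern (C1 carboxyl, C2 hydroxyl, C6 chain, C3–C5 unsubstituted), which is that of a folded tetraketide lacking only the C4 oxygen. A TiCl4-mediated [3+3] cycloaromatisation joins the bis(silyl enol ether) of methyl acetoacetate (C1–C3 and the ester) to a β-methoxy enone (C4–C6 and the chain). It forms both bonds, the benzene ring and the complete substitution pattern in one operation. The precursor, (E)-1-methoxy-15-phenylpentadec-1-en-3-one, carries the whole 12-phenyldodecyl chain on its ketone carbon and comes from 11-bromoundecanoic acid in four steps. Saponification finishes the synthesis.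

Key step: step 7

Remark: the target has no stereocentre and no stereogenic double bond, so it is achiral and exists as one compound only; no enantiocontrol is needed.

Step 1
Reactants: 1 11-bromoundecanoic acid; 2 phenethylmagnesium chloride (2-phenylethylmagnesium chloride, commercial 1.0 M solution in THF)
Product: 4 13-phenyltridecanoic acid, via chloromagnesium 11-bromoundecanoate 3 (not isolated)
Conditions: 2 (1.0 equiv), THF, −20 °C; then Li2CuCl4 (3 mol %) and 2 (1.3 equiv), −20 °C → rt; 1 M HCl; base/acid extraction, recrystallisation
Reagents that add atoms: none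
Why: The first equivalent of 2 only deprotonates the acid to the salt 3, whose carboxylate is inert to Grignard reagents, and the copper-catalysed sp3–sp3 cross-coupling of a primary alkyl Grignard reagent with a primary alkyl bromide (Kochi-type coupling) then joins C11 to the phenethyl carbon, the acidic product being separable from neutral by-products by extraction.

Step 2
Reactants: 4 13-phenyltridecanoic acid
Product: 6 N-methoxy-N-methyl-13-phenyltridecanamide, via 1-(imidazol-1-yl)-13-phenyltridecan-1-one 5 (not isolated)
Conditions: CDI (1.2 equiv), CH2Cl2, rt, 1 h; MeNH(OMe)·HCl (1.5 equiv), rt, 12 h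
Reagents that add atoms: N,O-dimethylhydroxylamine hydrochloride, CNOC.Cl; 1,1'-carbonyldiimidazole, O=C(n1ccnc1)n1ccnc1 (imidazolyl group of 5 only)
Why: Amide formation through the acyl imidazolide is mild for an unhindered aliphatic acid, needs no added base because imidazole takes up the HCl, and touches neither the chain nor the phenyl ring.

Step 3
Reactants: 6 N-methoxy-N-methyl-13-phenyltridecanamide; 7 ethynylmagnesium bromide (commercial 0.5 M solution in THF)
Product: 9 15-phenylpentadec-1-yn-3-one, via bromomagnesium 3-[methoxy(methyl)amino]-15-phenylpentadec-1-yn-3-olate 8 (not isolated)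
Conditions: 7 (2.0 equiv), THF, 0 °C → rt; reverse quench into ice-cold 1 M HCl/Et2O
Reagents that add atoms: none
Why: In this Weinreb ketone synthesis the alkynyl Grignard reagent adds once to give the five-membered magnesium chelate 8 (racemic, transient), which collapses to the ketone only on quenching, and the reverse quench into cold acid protonates the released N,O-dimethylhydroxylamine before it can add to the ynone.

Step 4
Reactants: 9 15-phenylpentadec-1-yn-3-one
Product: 10 (E)-1-methoxy-15-phenylpentadec-1-en-3-one
Conditions: MeOH (3 equiv), DABCO (10 mol %), CH2Cl2, 0 °C → rt; chromatography on Et3N-deactivated silica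
Reagents that add atoms: methanol, CO
Why: The amine-catalysed oxa-Michael addition of methanol to a terminal ynone runs through a β-ammonium enone and an addition–elimination that should give the thermodynamically preferred E vinylogous ester, and limiting methanol and time suppresses a second addition to the β,β-dimethoxy ketone.

Step 5
Reactants: 11 methyl acetoacetate
Product: 12 methyl 3-(trimethylsilyloxy)but-2-enoate (E/Z mixture, geometry of no consequence)
Conditions: TMSCl (1.5 equiv), Et3N (1.5 equiv), toluene, rt, 48 h; filtration under argon, distillation
Reagents that add atoms: chlorotrimethylsilane, C[Si](C)(C)Cl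
Why: O-Silylation of the strongly enolised β-keto ester with TMSCl and a tertiary amine (soft enolisation) gives the β-silyloxy enoate, whose double-bond geometry is erased in the next step.

Step 6
Reactants: 12 methyl 3-(trimethylsilyloxy)but-2-enoate
Product: 14 1-methoxy-1,3-bis(trimethylsilyloxy)buta-1,3-diene (ketene acetal geometry of no consequence), via lithium 1-methoxy-3-(trimethylsilyloxy)buta-1,3-dien-1-olate 13 (not isolated)
Conditions: LDA (commercial solution, 1.2 equiv), THF, −78 °C, 1 h; TMSCl (1.3 equiv), −78 °C → rt; pentane, filtration under argon, used at once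
Reagents that add atoms: chlorotrimethylsilane, C[Si](C)(C)Cl; lithium diisopropylamide, [Li]N(C(C)C)C(C)C (lithium of 13 only)
Why: Kinetic γ-deprotonation of the vinylogous ester 12 by LDA gives the dienolate 13, which the hard electrophile TMSCl traps on oxygen (silyl ketene acetal formation) to give the 1,3-bis(silyl enol ether).

Step 7
Reactants: 10 (E)-1-methoxy-15-phenylpentadec-1-en-3-one; 14 1-methoxy-1,3-bis(trimethylsilyloxy)buta-1,3-diene
Product: 17 methyl 2-hydroxy-6-(12-phenyldodecyl)benzoate, via methyl 7-oxo-19-phenyl-3-(trimethylsilyloxy)nonadeca-2,5-dienoate 15 (not isolated), via methyl 2-oxo-6-(12-phenyldodecyl)-6-(trimethylsilyloxy)cyclohex-4-ene-1-carboxylate 16 (not isolated)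
Conditions: 14 (1.5 equiv), TiCl4 (1.1 equiv), 4 Å MS, CH2Cl2, −78 °C → rt, 14 h; 10% aq HCl
Reagents that add atoms: none
Why: TiCl4 binds the carbonyl oxygen of the vinylogous ester 10, so that its unhindered methoxy-bearing CH becomes the most electrophilic site, and the terminal CH2 of 14, the most nucleophilic carbon of the diene, adds there in a vinylogous Mukaiyama–Michael addition with loss of the methoxy group, which forms C3–C4 (ring numbering of 17 throughout) and gives 15. Reversible re-addition of chloride or methoxide at C4 lets the C4–C5 double bond of 15 change geometry, the chain folds, and the remaining silyl (or titanium) enolate carbon attacks the titanium-activated ketone in an intramolecular Mukaiyama aldol addition, which forms C1–C6 and gives 16. This closure of the only new ring, the six-membered carbocycle, is 6-exo-trig at the ketone and is favoured whether the chelated β-keto ester enolate is read as enolexo (ester enolate form) or as enolendo (ketone enolate form). Loss of the tertiary silyloxy group from 16 and tautomerisation of the cyclohexadienone give the hydrogen-bonded phenol 17, aromatisation making the sequence irreversible; the two stereocentres of 16 are transient and no stereocentre remains. The closest known reaction type is the TiCl4-mediated [3+3] cyclisation of 1,3-bis(silyl enol ethers) with 3-alkoxy- and 3-silyloxy-2-en-1-ones to give salicylates. The selectivity needed is regiochemical, chain at C6 and not at C4, and it is secured by the push–pull enone, whose ketone carbon is deactivated by conjugation and flanked by the chain until the β-carbon has reacted, which is why 10 must be free of its β,β-dimethoxy ketone; the saturated chain and the distal phenyl ring are inert.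

Step 8
Reactants: 17 methyl 2-hydroxy-6-(12-phenyldodecyl)benzoate
Product: 19 2-hydroxy-6-(12-phenyldodecyl)benzoic acid, via dipotassium 2-oxido-6-(12-phenyldodecyl)benzoate 18 (not isolated)
Conditions: KOH (10 equiv), DMSO/H2O 4:1, 90 °C, 12 h; 1 M HCl, 0 °C, to pH 2; recrystallisation
Reagents that add atoms: potassium hydroxide, [K+].[OH-]
Why: BAc2 saponification with poorly solvated hydroxide in aqueous DMSO should overcome the di-ortho hindrance and the deactivation by the phenoxide, the dianion 18 resists decarboxylation, cold acidification releases the salicylic acid, and nothing else in the molecule is base-sensitive.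

Compound list
1 | 11-bromoundecanoic acid | O=C(O)CCCCCCCCCCBr | starting material
2 | phenethylmagnesium chloride | Cl[Mg]CCc1ccccc1 | starting material
3 | chloromagnesium 11-bromoundecanoate | Cl[Mg]OC(=O)CCCCCCCCCCBr | intermediate
4 | 13-phenyltridecanoic acid | O=C(O)CCCCCCCCCCCCc1ccccc1 | intermediate
5 | 1-(imidazol-1-yl)-13-phenyltridecan-1-one | O=C(CCCCCCCCCCCCc1ccccc1)n1ccnc1 | intermediate
6 | N-methoxy-N-methyl-13-phenyltridecanamide | CON(C)C(=O)CCCCCCCCCCCCc1ccccc1 | intermediate
7 | ethynylmagnesium bromide | C#C[Mg]Br | starting material
8 | bromomagnesium 3-[methoxy(methyl)amino]-15-phenylpentadec-1-yn-3-olate (racemic, transient) | C#CC(O[Mg]Br)(CCCCCCCCCCCCc1ccccc1)N(C)OC | intermediate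
9 | 15-phenylpentadec-1-yn-3-one | C#CC(=O)CCCCCCCCCCCCc1ccccc1 | intermediate
10 | (E)-1-methoxy-15-phenylpentadec-1-en-3-one | CO/C=C/C(=O)CCCCCCCCCCCCc1ccccc1 | intermediate
11 | methyl acetoacetate | COC(=O)CC(C)=O | starting material
12 | methyl 3-(trimethylsilyloxy)but-2-enoate (E/Z mixture) | COC(=O)C=C(C)O[Si](C)(C)C | intermediate
13 | lithium 1-methoxy-3-(trimethylsilyloxy)buta-1,3-dien-1-olate | [Li]OC(OC)=CC(=C)O[Si](C)(C)C | intermediate
14 | 1-methoxy-1,3-bis(trimethylsilyloxy)buta-1,3-diene (geometry of no consequence) | COC(O[Si](C)(C)C)=CC(=C)O[Si](C)(C)C | intermediate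
15 | methyl 7-oxo-19-phenyl-3-(trimethylsilyloxy)nonadeca-2,5-dienoate (alkene geometries not fixed; titanium may replace silicon on oxygen) | COC(=O)C=C(CC=CC(=O)CCCCCCCCCCCCc1ccccc1)O[Si](C)(C)C | intermediate
16 | methyl 2-oxo-6-(12-phenyldodecyl)-6-(trimethylsilyloxy)cyclohex-4-ene-1-carboxylate (racemic diastereomer mixture, transient) | COC(=O)C1C(=O)CC=CC1(CCCCCCCCCCCCc2ccccc2)O[Si](C)(C)C | intermediate
17 | methyl 2-hydroxy-6-(12-phenyldodecyl)benzoate | COC(=O)c1c(O)cccc1CCCCCCCCCCCCc1ccccc1 | intermediate
18 | dipotassium 2-oxido-6-(12-phenyldodecyl)benzoate | [K+].[K+].[O-]C(=O)c1c([O-])cccc1CCCCCCCCCCCCc1ccccc1 | intermediate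
19 | 2-hydroxy-6-(12-phenyldodecyl)benzoic acid (achiral) | O=C(O)c1c(O)cccc1CCCCCCCCCCCCc1ccccc1 | target

Total step count: 8. Longest linear sequence: 6 (steps 1, 2, 3, 4, 7, 8); steps 5 and 6 form the short second branch.

Steps most likely to fail

First, step 7. The diene may be hydrolysed or may self-condense at titanium before it meets the enone. The open-chain adduct may fail to fold and close. Site selectivity may also erode, so that part of the chain ends at C4. In the fallback the ring is bought rather than built, and the chain is attached by cross-coupling. It sets out from 2, which is coupled with commercial 10-bromodec-1-ene under the copper catalysis of step 1 to give 12-phenyldodec-1-ene F1. Hydroboration with 9-BBN-H in THF gives 9-(12-phenyldodecyl)-9-borabicyclo[3.3.1]nonane F2, which is used in solution. Commercial 5-hydroxy-2,2-dimethyl-4H-1,3-benzodioxin-4-one is converted with Tf2O and pyridine into 2,2-dimethyl-4-oxo-4H-1,3-benzodioxin-5-yl trifluoromethanesulfonate F3. A B-alkyl Suzuki–Miyaura coupling of the borane with the triflate [PdCl2(dppf), K3PO4, THF/DMF, 60 °C] gives 2,2-dimethyl-5-(12-phenyldodecyl)-4H-1,3-benzodioxin-4-one F4. KOH in aqueous THF followed by cold acid opens the dioxinone with loss of acetone, so the fallback comes back to the route at 19.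

Second, step 3. The liberated N,O-dimethylhydroxylamine may add in conjugate fashion to the ynone during the quench, or the terminal ynone may oligomerise under the basic conditions. In the fallback the carbonyl group is made by oxidation, with no amine present. It sets out from 6, which DIBAL-H (THF, −78 °C) reduces to 13-phenyltridecanal F5. Addition of 7 (THF, 0 °C) gives racemic 15-phenylpentadec-1-yn-3-ol F6. Oxidation of this propargylic alcohol with activated MnO2 (CH2Cl2, rt) brings the fallback back to the route at 9.

Third, step 8. Acyl–oxygen cleavage may stall, because the ester carbonyl is shielded by two ortho substituents and deactivated by the neighbouring phenoxide. Forcing the temperature, or acidifying while hot, invites protodecarboxylation. The fallback cleaves the O–CH3 bond by SN2 attack instead of attacking the shielded carbonyl. It sets out from 17. Sodium ethanethiolate (3 equiv) in DMF at 100 °C attacks the unhindered methyl carbon and gives disodium 2-oxido-6-(12-phenyldodecyl)benzoate F7, which cold 1 M HCl converts into 19.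

Further compounds
F1 | step 7 | 12-phenyldodec-1-ene | C=CCCCCCCCCCCc1ccccc1
F2 | step 7 | 9-(12-phenyldodecyl)-9-borabicyclo[3.3.1]nonane | c1ccccc1CCCCCCCCCCCCB1C2CCCC1CCC2
F3 | step 7 | 2,2-dimethyl-4-oxo-4H-1,3-benzodioxin-5-yl trifluoromethanesulfonate | CC1(C)OC(=O)c2c(OS(=O)(=O)C(F)(F)F)cccc2O1
F4 | step 7 | 2,2-dimethyl-5-(12-phenyldodecyl)-4H-1,3-benzodioxin-4-one | CC1(C)OC(=O)c2c(CCCCCCCCCCCCc3ccccc3)cccc2O1
F5 | step 3 | 13-phenyltridecanal | O=CCCCCCCCCCCCCc1ccccc1
F6 | step 3 | 15-phenylpentadec-1-yn-3-ol (racemic) | C#CC(O)CCCCCCCCCCCCc1ccccc1
F7 | step 8 | disodium 2-oxido-6-(12-phenyldodecyl)benzoate | [Na+].[Na+].[O-]C(=O)c1c([O-])cccc1CCCCCCCCCCCCc1ccccc1
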